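If G takes J out of the round one for one, a flask has 0.0800 mM of J to work with here, and I called this, the charge of J less the charge of G, the live J.

common to all: Z 0.58 mM (held); J 0.25 mM

|  | Q | G | remark | time |
|---|---|---|---|---|
| Friday's | 0.014 M | 0.17 mM | run made earlier |  |
| Saturday's | 0.022 M | 0.17 mM | run made earlier |  |
| Sunday's | 0.010 M | 0.34 mM | run made earlier |  |
| flask | 0.010 M | 0.17 mM |  | 2.5 h |

| run | time / h | L / % |
|---|---|---|
| Friday's | 0.167 | 2.5 |
| Friday's | 0.500 | 8.0 |
| Friday's | 0.833 | 11.5 |
| Friday's | 1.33 | 17.4 |
| Friday's | 2.00 | 24.4 |
| Friday's | 2.50 | 28.0 |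
| Friday's | 3.00 | 32.5 |
| Saturday's | 0.250 | 2.6 |
| Saturday's | 0.333 | 3.7 |
| Saturday's | 0.500 | 5.6 |
| Saturday's | 0.833 | 9.7 |
| Saturday's | 1.33 | 14.4 |
| Saturday's | 2.00 | 20.5 |
| Saturday's | 3.00 | 28.5 |
| Sunday's | 0.667 | 1.8 |
| Sunday's | 1.33 | 1.8 |
| Sunday's | 2.00 | 2.0 |
| Sunday's | 2.50 | 1.6 |
| Sunday's | 3.00 | 2.1 |

(scatter of a reading: 0.3 percentage points)

- at the start none of D is dissolved
- steps that have been proposed: Z <-> D; Q + D + J -> J + L; Q + D -> E; J + G -> X

* amount of L at 2.5 h, in percent of the Q charged
* the change that raises the amount of L at 2.5 h, in percent of the Q charged most ("none" if none brings more than 2 percentage points) (north-east / south-east / west / none)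
* amount of L at 2.5 h, in percent of the Q charged, after north-east

- north-east: doubling the transfer coefficient of Z, all else as stated
- south-east: doubling the amount of J, all else as stated
- west: doubling the saturation concentration of Z, all else as stated

Sunday's run looks nearly like this flask, with the same Q and J, but its G stood at 0.34 mM against 0.25 mM of J, so its charge of G lay 0.0900 mM above its charge of J, and by this count Sunday's run had no live J. Its L lay near 0.186 mM from the first reading to the last. This flask keeps its live J, so I expected its L to go on rising.

Friday's and Saturday's runs hold the same live J, so I read the answer from them. Friday's gave 28.0% at 2.50 h. Saturday's has no reading there, so I replaced its curve by the mean of its readings on either side, 24.5%. The same step on Friday's gives 28.4%, off its reading by 0.45 percentage points. A straight line through these two percentages, carried down to 10 mM of Q, gave me 29.8%. Doubling J takes the live J to 0.330 mM, a factor of 4.12, beyond the doubling in the other two changes, so I chose south-east.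

The forecast gave 30%, south-east, and 34% after north-east, holding of the later rates that “the surviving catalyst limits them”.

The flask gave 30.5%, and south-east was the best change, with a gain of 38 points against 12 points for west and 3.3 points for north-east, which read 33.8%.

    Z ⇌ D, rate k1*(csat - [D]) (kL = 16.0 h⁻¹)
    Q + D + J → J + L (k = 5.90 × 10⁶ M⁻² h⁻¹)
    Q + D → E (k = 580 M⁻¹ h⁻¹)
    J + G → X (k = 90000 M⁻¹ h⁻¹)

With the live J of 0.0800 mM in the step, the constants put the selectivity factor, the flow of Q into E over its flow into L, at 1.23. At 2.50 h this flask held more E than L, 35.5% against 30.5%.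

Readings and results come from a simulation for an exercise.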